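**Plan**

1. Rings: A = left benzene, B = left pyran, C = right benzene, D = right pyran. Retrosynthesis: first open ring D at O1'–C2' and C4'–C4a' to the para-phenol 8 and 3-methylbut-2-enal; then cut the C3–CH(CH3) bond between the halves to chromene 4 and a para-quinone methide (the ring-D-seco form of the presumed biosynthetic chromene/benzylic cation hetero-dimerisation); then open ring B the same way as ring D.
2. Forward: ring B is closed first (step 1), the quinone methide precursor is made (step 2), the two monomers are joined (step 3), and ring D is closed last (step 4).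
3. Enabling feature: in ring C the oxygen that becomes O1' of ring D sits para to C6', the carbon that carries the stereogenic CH(CH3). As a free OH it first generates the quinone methide and binds the catalyst, then serves the annulation. Its two ortho carbons (future C4a' and C8') are equivalent, and the other phenol (C5–OH of ring A) has no free ortho carbon, so only one chromene can form.
4. Stereochemistry: the single stereocenter (S) is set in step 3 by a chiral phosphoric acid and afterwards meets only basic conditions.

Key step: step 4

Remark: the benzylic stereocenter of the target is S (CIP order aryl > chromen-3-yl > CH3 > H). The catalyst enantiomer that delivers this sense in step 3 is assigned by a test reaction.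

**Route**

Step 1
Reactants: 1 1-(2,4-dihydroxy-6-methoxyphenyl)ethan-1-one; 2 3-methylbut-2-enal
Product: 4 1-(5-hydroxy-7-methoxy-2,2-dimethyl-2H-chromen-6-yl)ethan-1-one, via ortho-quinone methide 3 (not isolated)
Conditions: pyridine, 120 °C, sealed tube, argon
Reagents that add atoms: none
Why: Pyridine-promoted formal [3+3] chromenylation (Knoevenagel-type C-alkylation of the phenol by the enal, loss of water to 3, oxa-6π electrocyclization) is a standard entry to 2,2-dimethylchromenes from resorcinol ketones; closure should engage the unchelated 4-OH and the carbon between the two hydroxyls, which gives the 5-hydroxy-6-acetyl-7-methoxy pattern, and any regioisomer closed at the other ortho carbon is removed by chromatography.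

Step 2
Reactants: 5 4-hydroxy-2,6-dimethoxybenzaldehyde
Product: 6 4-(1-hydroxyethyl)-3,5-dimethoxyphenol (racemic)
Conditions: MeMgBr (3.5 equiv), THF, 0 °C to 40 °C; then pH 7 buffer, 0 °C
Reagents that add atoms: methylmagnesium bromide, C[Mg]Br
Why: Grignard addition in which the first equivalent forms the magnesium phenoxide and further equivalents add to the aldehyde, as is routine for 4-hydroxybenzaldehydes; the carbinol centre is left racemic because it is erased when 6 ionises in step 3, and 6 is kept cold, free of acid and used crude because it should lose water easily.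

Step 3
Reactants: 4 1-(5-hydroxy-7-methoxy-2,2-dimethyl-2H-chromen-6-yl)ethan-1-one; 6 4-(1-hydroxyethyl)-3,5-dimethoxyphenol
Product: 8 1-[5-hydroxy-3-[(1S)-1-(4-hydroxy-2,6-dimethoxyphenyl)ethyl]-7-methoxy-2,2-dimethyl-2H-chromen-6-yl]ethan-1-one, via para-quinone methide 7 (not isolated)
Conditions: TRIP [3,3'-bis(2,4,6-triisopropylphenyl)-1,1'-binaphthyl-2,2'-diyl hydrogen phosphate] (10 mol%, using the enantiomer that gives the S centre of 8), 4 (2.5 equiv, excess recovered), 6 added over 6 h, 4 Å MS, toluene, −20 °C
Reagents that add atoms: none
Why: Proposed new method: the chiral phosphoric acid should dehydrate 6 to para-quinone methide 7 and hold it by a hydrogen bond to its carbonyl oxygen while the phosphoryl oxygen engages the C5 hydroxyl of 4 (an ortho-hydroxystyrene), so that the electron-rich C3 of 4 adds to one enantiotopic face of the exocyclic carbon of 7 (1,6-addition) and the resulting C4 benzylic cation, stabilised by three ring oxygens, loses the C3 proton to restore the chromene, which sets the S centre under catalyst control; the closest known reaction type is the chiral-phosphoric-acid-catalysed enantioselective 1,6-addition of indoles, naphthols and ortho-hydroxystyrenes to para-quinone methides generated in situ from para-hydroxybenzyl alcohols, not yet shown with a 2H-chromene as the alkene nucleophile.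

Step 4
Reactants: 8 1-[5-hydroxy-3-[(1S)-1-(4-hydroxy-2,6-dimethoxyphenyl)ethyl]-7-methoxy-2,2-dimethyl-2H-chromen-6-yl]ethan-1-one; 2 3-methylbut-2-enal
Product: 10 1-[3-[(1S)-1-(5,7-dimethoxy-2,2-dimethyl-2H-chromen-6-yl)ethyl]-5-hydroxy-7-methoxy-2,2-dimethyl-2H-chromen-6-yl]ethan-1-one, via ortho-quinone methide 9 (not isolated)
Conditions: pyridine, 120 °C, sealed tube, argon
Reagents that add atoms: none
Why: Pyridine forms the phenoxide of 8, whose ortho carbon adds to the aldehyde of 2 (Knoevenagel-type aldol), water is lost to give ortho-quinone methide 9, and 9 closes by thermal oxa-6π electrocyclization. The closest known reaction type is the pyridine-promoted chromenylation of phenols with 3-methylbut-2-enal (formal [3+3] annulation), the same reaction as in step 1. Ring D closes by disrotatory 6π electrocyclization of the 1-oxatriene O=C8a'–C4a'=C4'–C3'=C2', the carbonyl oxygen bonding to the gem-dimethyl terminus (formally 6-endo), driven by re-aromatisation of ring C. No new stereocenter arises because C2' carries two methyl groups, and the S centre should stay intact because the medium is basic, so the acid-catalysed reversal of step 3 through a quinone methide cannot run. The step needs site selectivity between two phenols and between ortho carbons: the C5–OH of ring A is hydrogen-bonded to the acetyl group and both of its ortho carbons are substituted, whereas the two ortho carbons of the ring C phenol are equivalent by rotation about the aryl–CH bond, so only one chromene can form. Pyridine is too weak a base to enolise the acetyl group toward aldol condensation with 2.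

**Compound list**

1 | 1-(2,4-dihydroxy-6-methoxyphenyl)ethan-1-one | CC(=O)c1c(O)cc(O)cc1OC | starting material
2 | 3-methylbut-2-enal | CC(C)=CC=O | starting material
3 | 4-acetyl-5-hydroxy-3-methoxy-6-(3-methylbut-2-en-1-ylidene)cyclohexa-2,4-dien-1-one (ortho-quinone methide, dienyl chain syn to the carbonyl) | CC(=O)C1=C(O)/C(=C/C=C(C)C)C(=O)C=C1OC | intermediate (not isolated)
4 | 1-(5-hydroxy-7-methoxy-2,2-dimethyl-2H-chromen-6-yl)ethan-1-one | COc1cc2c(c(O)c1C(C)=O)C=CC(C)(C)O2 | intermediate
5 | 4-hydroxy-2,6-dimethoxybenzaldehyde | COc1cc(O)cc(OC)c1C=O | starting material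
6 | 4-(1-hydroxyethyl)-3,5-dimethoxyphenol (racemic) | COc1cc(O)cc(OC)c1C(C)O | intermediate
7 | 4-ethylidene-3,5-dimethoxycyclohexa-2,5-dien-1-one (para-quinone methide) | CC=C1C(OC)=CC(=O)C=C1OC | intermediate (not isolated)
8 | 1-[5-hydroxy-3-[(1S)-1-(4-hydroxy-2,6-dimethoxyphenyl)ethyl]-7-methoxy-2,2-dimethyl-2H-chromen-6-yl]ethan-1-one | COc1cc2c(c(O)c1C(C)=O)C=C([C@H](C)c1c(OC)cc(O)cc1OC)C(C)(C)O2 | intermediate
9 | 1-[3-[(1S)-1-[2,6-dimethoxy-3-(3-methylbut-2-en-1-ylidene)-4-oxocyclohexa-1,5-dien-1-yl]ethyl]-5-hydroxy-7-methoxy-2,2-dimethyl-2H-chromen-6-yl]ethan-1-one (ortho-quinone methide, dienyl chain syn to the carbonyl) | COc1cc2c(c(O)c1C(C)=O)C=C([C@H](C)C1=C(OC)/C(=C/C=C(C)C)C(=O)C=C1OC)C(C)(C)O2 | intermediate (not isolated)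
10 | 1-[3-[(1S)-1-(5,7-dimethoxy-2,2-dimethyl-2H-chromen-6-yl)ethyl]-5-hydroxy-7-methoxy-2,2-dimethyl-2H-chromen-6-yl]ethan-1-one | COc1cc2c(c(O)c1C(C)=O)C=C([C@H](C)c1c(OC)cc3c(c1OC)C=CC(C)(C)O3)C(C)(C)O2 | target

**Step count**

Total steps: 4. Longest linear sequence: 3 steps (1 → 4 → 8 → 10, or 5 → 6 → 8 → 10).

**Steps most likely to fail**

Step 3 (bears the label). What may go wrong: poor facial selectivity, because the catalyst binds the quinone methide far from the reacting carbon and the C5 hydroxyl of 4 is partly occupied by the acetyl group; the electron-rich phenol ring of 6 or 8 may also be alkylated by 7 in competition with C3 of 4. Fallback, setting out from 4 and 6 and coming back at 8: the union is run without asymmetric induction, with an achiral Brønsted acid (diphenyl phosphate, 10 mol%, CH2Cl2, 0 °C, slow addition of 6 to excess 4). This is the ordinary acid-catalysed 1,6-addition to a quinone methide formed in situ and should give the racemic phenol F1. The enantiomers are then separated by preparative chromatography on a chiral stationary phase (amylose tris(3,5-dimethylphenylcarbamate)). The S enantiomer is 8 and goes on to step 4; the R enantiomer F2 is set aside.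

Step 4. What may go wrong: slow C-alkylation of a mono-phenol that is less activated than a resorcinol, polymerisation of the enal, and thermal decomposition of 8 or autoxidation of its phenoxide during long heating. Fallback, setting out from 8 and coming back at 10: the unchelated para-phenol is alkylated with 3-chloro-3-methylbut-1-yne (K2CO3, KI, CuI 5 mol%, acetone, 55 °C) to the aryl 1,1-dimethylpropargyl ether F3; the chelated C5–OH should not react. F3 is then heated without additive (xylene, 140 °C). Aromatic Claisen rearrangement to either equivalent ortho carbon, enolisation, [1,5]-hydrogen shift and oxa-6π electrocyclization should close ring D and give 10 under neutral conditions.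

Step 2. What may go wrong: incomplete addition to the deactivated, hindered phenoxide aldehyde, and loss of the product by dehydration and oligomerisation during work-up. Fallback, setting out from 5 and coming back at 6: the phenol is silylated (TBSCl, imidazole, DMF, rt) to the silyl ether aldehyde F4, which is a normal electrophile; MeMgBr (1.3 equiv, THF, −78 °C to 0 °C) gives the silyl ether alcohol F5, which can be stored; 6 is released just before step 3 (TBAF, THF, 0 °C, then pH 7 buffer) and used at once.

**Further compounds**

F1 | step 3 | racemic 1-[5-hydroxy-3-[1-(4-hydroxy-2,6-dimethoxyphenyl)ethyl]-7-methoxy-2,2-dimethyl-2H-chromen-6-yl]ethan-1-one | COc1cc2c(c(O)c1C(C)=O)C=C(C(C)c1c(OC)cc(O)cc1OC)C(C)(C)O2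
F2 | step 3 | 1-[5-hydroxy-3-[(1R)-1-(4-hydroxy-2,6-dimethoxyphenyl)ethyl]-7-methoxy-2,2-dimethyl-2H-chromen-6-yl]ethan-1-one | COc1cc2c(c(O)c1C(C)=O)C=C([C@@H](C)c1c(OC)cc(O)cc1OC)C(C)(C)O2
F3 | step 4 | 1-[3-[(1S)-1-[2,6-dimethoxy-4-(2-methylbut-3-yn-2-yloxy)phenyl]ethyl]-5-hydroxy-7-methoxy-2,2-dimethyl-2H-chromen-6-yl]ethan-1-one | COc1cc2c(c(O)c1C(C)=O)C=C([C@H](C)c1c(OC)cc(OC(C)(C)C#C)cc1OC)C(C)(C)O2
F4 | step 2 | 4-[tert-butyl(dimethyl)silyl]oxy-2,6-dimethoxybenzaldehyde | COc1cc(O[Si](C)(C)C(C)(C)C)cc(OC)c1C=O
F5 | step 2 | 1-[4-[tert-butyl(dimethyl)silyl]oxy-2,6-dimethoxyphenyl]ethan-1-ol (racemic) | COc1cc(O[Si](C)(C)C(C)(C)C)cc(OC)c1C(C)O
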